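## The problem

The target joins two oxygen heterocycles through ring B. One is a 2',6'-diaryl-3,7-dioxabicyclo[3.3.0]octane (atoms C1'–C8', ring A guaiacyl on C2', ring B on C6'). The other is a 2-aryl-3-hydroxymethyl-7-methoxy-2,3-dihydrobenzofuran (O1 to C7a, ring B = benzo ring, ring C = guaiacyl on C2), and C6' is bonded to C5. There are six stereocentres, (2S,3S) and (1'S,2'S,5'S,6'S), and both ring systems are the less stable isomers: C2-aryl and C3-CH2OH are cis, and both aryl groups of the furofuran sit on the concave (endo) face. Each benzylic C–O carbon (C2, C2', C6') carries a para-oxygenated aryl group, so acid, Lewis acid or a leaving group at these carbons opens a stabilised cation or quinone methide that re-closes to the trans or exo isomer. These bonds must therefore never be made or broken at the stereogenic carbon, and nothing ionising may follow their formation. The two halves are insulated from each other by the arene, so each needs its absolute configuration from a reagent; within each half the pairs C2/C3, C1'/C2' and C5'/C6' are anti-aldol relationships (an aryl carbinol next to a carbon bearing a CH2O unit). The end game is limited by the free phenols (base opens p-hydroxybenzyl ethers), the primary alcohol and the hydrogenolysable benzylic ethers. The enabling feature is that every ring oxygen has a second, non-stereogenic partner: O1 is bonded to the aromatic carbon C7a (ortho to C3a, the phenolic carbon of vanillin), and O3' and O7' are bonded to the primary carbons C4' and C8'. All three ether rings can therefore be closed away from the benzylic centres, with their configuration already in place.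

## Retrosynthesis

**Protecting groups (35 from 34 from 33).** No skeletal bond is cut. The phenols of rings A and C are carried as benzyl ethers and the C3 hydroxymethyl as a tert-butyldiphenylsilyl ether. The silyl group is taken off first, with buffered fluoride, while no phenoxide can form; the benzyl ethers go last by neutral hydrogenolysis. The reverse order would expose p-hydroxybenzyl ethers to fluoride base. The forward steps must leave C2–O1, C2'–O3' and C6'–O7' untouched.

**Furofuran ring closure (33 from tetraol 31 through bis-mesylate 32).** The cuts are O3'–C4' and O7'–C8', the two furofuran C–O bonds that end at primary carbons. Cutting the benzylic bonds O3'–C2' and O7'–C6' instead would mean substitution at p-alkoxybenzylic centres and would deliver the exo isomers. The precursor 31 is acyclic and its four stereocentres are two anti-aldol pairs. The forward reaction must sulfonylate the two primary hydroxyls selectively; each secondary hydroxyl can then reach only one mesylate through a five-membered transition state, so the bicycle forms with retention at C2' and C6'.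

**Fragment union (31 from 30 from 29 from aldehyde 18 and imide 28).** The cut is C5'–C6', an anti-aldol bond between the ring B aldehyde carbon and the α-carbon of an acyl unit that already holds C1' and C2'. Against the neighbouring cut C1'–C5' (an enolate coupling of two halves), the aldol sets C5' and C6' together under auxiliary control and uses the aldehyde that the dihydrobenzofuran synthesis delivers. The precursors are the complete dihydrobenzofuran 18 and a small ring A fragment 28, so the valuable half enters late. The forward aldol must override the existing C1' centre and tolerate an electron-rich aldehyde.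

**Ring A fragment (28 from 26, 25, 24, 23 and 22; 22 from 20 and 12; 20 from 9 and 19).** The cut is C1'–C2', a second anti-aldol, between O-benzylvanillin 12 and the pent-4-enoyl imide 20. The imide carbonyl becomes C8' after reduction, and the terminal alkene is the latent C4' carboxyl that carries the next auxiliary. A succinate-type acyl unit would give C4' directly but would lactonise onto either hydroxyl. The alkene costs two oxidation steps but stays inert until needed. The forward sequence asks only for standard operations on a simple arene.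

**Key cut (18 from 17 from 16).** O1–C7a is cut, the aryl ether bond of the dihydrobenzofuran. The neighbouring cut O1–C2 would require displacement at the p-alkoxybenzylic carbon and is known to drift to the trans ring. Cutting at C7a leaves C2 as an ordinary secondary alcohol. The precursor 16 is an open-chain anti 1,3-diol derivative with an ortho aryl triflate. The forward step is a palladium-catalysed intramolecular aryl etherification that must outrun β-hydride elimination and triflate cleavage.

**Anti-aldol for C2/C3 (16 from 15 from 14; 14 from 11 and 12).** The cut is C2–C3, between O-benzylvanillin 12 and the arylacetyl imide 11 made with auxiliary 9. The anti relationship of the open chain is exactly the cis relationship of the ring, so no later correction is needed. The precursors are an arylacetic acid and a commercial aldehyde. The forward reaction must give the anti diastereomer in the right absolute sense.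

**Ring B building block (11 from 8, 7, 6, 5, 4 and 3; 3 from 1 and 2).** The C3a–C3 bond comes from an aromatic Claisen rearrangement of vanillin allyl ether 3, which places the side chain ortho to the phenol that becomes the triflate. The allyl group is then degraded by one carbon to the acetic acid 8. Vanillin supplies the C5 aldehyde carbon, the C7 methoxy group and the C7a oxygen position in the correct pattern, so no aromatic substitution chemistry is needed.

## Roads not taken

**Alternative 1:** The cut runs through the ring A tetrahydrofuran at C2'–O3' and C4'–C5', with formaldehyde as the O3'–C4' unit. In the forward direction Sn(OTf)2 activates the exo-aryl cyclopropane-fused lactone A1. The formaldehyde oxygen opens the cyclopropane at the aryl-bearing carbon with inversion, and the lactone enolate closes on the resulting oxocarbenium carbon to give lactone A2 with ring A endo.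

- Merits: the endo aryl group comes from a stereospecific inversion. A1 is a few steps from a cinnamyl alcohol by asymmetric intramolecular cyclopropanation. The lactone carbonyl of A2 is a ready handle for ring B. For the furofuran this road needs roughly half the steps of the chosen one.
- Weak points: a cyclopropane with a single acceptor needs a strong Lewis acid, and its p-alkoxyphenyl donor can open to a free benzylic cation, which would erode both the inversion and the enantiopurity. Ring B would then have to be attached at the lactone carbon of A2 by organometallic addition and Lewis-acid lactol reduction. That asks for a metalated dihydrobenzofuran in place of the aldehyde and exposes the cis ring and the endo C2' ether to ionising conditions.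
- Comparison: against its brevity the chosen plan sets this: every benzylic centre is fixed by auxiliary-controlled C–C bond formation, and no Lewis acid is used once a sensitive ring exists.

**Alternative 2:** The cut is C3–C3a, made by contracting a six-membered ring. Irradiation of the 3-diazochromanone A3 expels nitrogen, the ring B carbon migrates from the carbonyl carbon to C3 (Wolff rearrangement), and methanol traps the ketene. Kinetic protonation anti to the C2 aryl group gives the cis ester A4.

- Merits: C2 is never ionised during the contraction. A3 is available in a few steps by chalcone cyclisation and diazo transfer, so the cis ring is reached in clearly fewer steps than the eleven needed for 17. The bromide is a handle for C5.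
- Weak points: the cis outcome rests on kinetic protonation, and the C3 centre of A4 is benzylic and α to an ester, so it can epimerise to trans until it is reduced. The absolute configuration depends on an enantioenriched 2-arylchromanone, a class that racemises by reversible oxa-Michael ring opening, especially under basic diazo transfer with an electron-rich 2-aryl group. The aldehyde carbon must still be introduced from the bromide.
- Comparison: this road is shorter. The chosen plan answers with one auxiliary aldol that fixes both centres in a known absolute sense, with no epimerisable centre after reduction, and with the aldehyde carbon carried from vanillin.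

**Alternative 3:** The cut is O7'–C6' and C5'–C6', so the ring B side tetrahydrofuran is assembled around the ring B aldehyde carbon. Me3SiOTf exchanges the hydroxymethyl oxygen of the cis-dihydrofuran A5 into the dimethyl acetal A6. The enol ether carbon attacks the oxocarbenium ion, and methanol caps C4' to give acetal A7. The C4' methoxy group is then removed reductively.

- Merits: this is the most convergent end game. The ring B acetal carbon is used directly, and two steps lead from A6 to the bis-endo furofuran, against six from aldehyde 18 in the chosen plan. The ring fusion and the endo C6' aryl group arise in one kinetically controlled cyclisation.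
- Weak points: Me3SiOTf and the following silane/Lewis acid reduction are the very conditions under which C2–O1 of the cis-dihydrobenzofuran in A6 and the new endo benzylic ethers ionise. C6' is set by substrate control only. A5 must be secured as a single cis enantiomer, which is not trivial.
- Comparison: if the cis-dihydrobenzofuran proved stable to these Lewis acids, this road would be the better one on step count. The chosen plan offsets its length with reagent control of all four furofuran centres from one auxiliary and with ring closures under base only.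

Key step: step 11

Assumption: the magnesium-catalysed anti-aldol additions are taken to proceed through the chelated Z-enolate, with attack on the face opposite the benzyl group (the sense of imide alkylation). This makes (S)-4-benzyl-2-oxazolidinone the auxiliary for all three aldol steps; were the sense reversed, the (R)-auxiliary would be used and nothing else would change.

Abbreviations in names: BnG = 4-benzyloxy-3-methoxyphenyl; ArT = 5-(1,3-dioxolan-2-yl)-3-methoxy-2-(trifluoromethylsulfonyloxy)phenyl; DHB = (2S,3S)-2-(4-benzyloxy-3-methoxyphenyl)-3-[(tert-butyldiphenylsilyloxy)methyl]-7-methoxy-2,3-dihydrobenzofuran-5-yl. Primed locants refer to the furofuran.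

## Route

Step 1
Reactants: 1 vanillin; 2 allyl bromide
Product: 3 4-allyloxy-3-methoxybenzaldehyde
Conditions: K2CO3, DMF, 60 °C
Reagents that add atoms: none
Why: Williamson etherification of the phenoxide with a primary allylic bromide; the aldehyde is inert to carbonate.

Step 2
Reactants: 3 4-allyloxy-3-methoxybenzaldehyde
Product: 4 3-allyl-4-hydroxy-5-methoxybenzaldehyde
Conditions: N,N-diethylaniline, 200 °C
Reagents that add atoms: none
Why: Aromatic Claisen rearrangement; only one ortho position is free, so the allyl group is delivered there and tautomerisation restores the phenol.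

Step 3
Reactants: 4 3-allyl-4-hydroxy-5-methoxybenzaldehyde
Product: 5 2-allyl-4-formyl-6-methoxyphenyl trifluoromethanesulfonate
Conditions: Tf2O, pyridine, CH2Cl2, 0 °C
Reagents that add atoms: trifluoromethanesulfonic anhydride, O=S(=O)(OS(=O)(=O)C(F)(F)F)C(F)(F)F
Why: O-sulfonylation of the phenol turns the former phenolic carbon (the future C7a) into the electrophile of the key step.

Step 4
Reactants: 5 2-allyl-4-formyl-6-methoxyphenyl trifluoromethanesulfonate
Product: 6 2-allyl-4-(1,3-dioxolan-2-yl)-6-methoxyphenyl trifluoromethanesulfonate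
Conditions: HOCH2CH2OH, TsOH (cat.), toluene, reflux (Dean–Stark)
Reagents that add atoms: ethylene glycol, OCCO
Why: Acid-catalysed acetalisation with azeotropic removal of water; the para triflate makes this dioxolane comparatively acid-stable for the oxidations and hydride reduction ahead.

Step 5
Reactants: 6 2-allyl-4-(1,3-dioxolan-2-yl)-6-methoxyphenyl trifluoromethanesulfonate
Product: 7 4-(1,3-dioxolan-2-yl)-2-methoxy-6-(2-oxoethyl)phenyl trifluoromethanesulfonate
Conditions: OsO4 (cat.), NaIO4, 2,6-lutidine, dioxane/H2O, rt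
Reagents that add atoms: osmium tetroxide, O=[Os](=O)(=O)=O; sodium periodate, [Na+].[O-]I(=O)(=O)=O
Why: Lemieux–Johnson cleavage of the terminal alkene removes one carbon; lutidine buffering protects the acetal, and the arylacetaldehyde is used crude.

Step 6
Reactants: 7 4-(1,3-dioxolan-2-yl)-2-methoxy-6-(2-oxoethyl)phenyl trifluoromethanesulfonate
Product: 8 (ArT)acetic acid
Conditions: NaClO2, NaH2PO4, 2-methyl-2-butene, t-BuOH/H2O, 0 °C to rt
Reagents that add atoms: sodium chlorite, [Na+].[O-]Cl=O
Why: Pinnick oxidation of the aldehyde to the acid; the phosphate buffer is too weak to open the triflate-deactivated dioxolane, and the alkene scavenges hypochlorite.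

Step 7
Reactants: 8 (ArT)acetic acid; 9 (S)-4-benzyl-2-oxazolidinone
Product: 11 (S)-4-benzyl-3-[(ArT)acetyl]oxazolidin-2-one, via mixed pivalic anhydride 10 (not isolated)
Conditions: t-BuCOCl, Et3N, THF, −20 °C; then 9, LiCl, rt
Reagents that add atoms: none
Why: N-acylation of the oxazolidinone through the mixed anhydride with LiCl activation; attack occurs at the less hindered arylacetyl carbonyl.

Step 8
Reactants: 11 (S)-4-benzyl-3-[(ArT)acetyl]oxazolidin-2-one; 12 4-benzyloxy-3-methoxybenzaldehyde
Product: 14 (S)-4-benzyl-3-[(2R,3S)-2-(ArT)-3-(BnG)-3-hydroxypropanoyl]oxazolidin-2-one, via trimethylsilyl ether 13 (not isolated)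
Conditions: MgCl2 (20 mol%), Et3N, Me3SiCl, EtOAc, rt; then Et3N·3HF, THF, 0 °C
Reagents that add atoms: none
Why: Magnesium-catalysed direct Evans anti-aldol: soft enolisation gives the chelated Z-enolate, the aldehyde adds on the face away from the benzyl group through a boat-like transition state, and silylation of the aldolate makes the addition irreversible. This sets C3 and C2 as the anti pair; buffered fluoride then frees the carbinol without touching the acetal.

Step 9
Reactants: 14 (S)-4-benzyl-3-[(2R,3S)-2-(ArT)-3-(BnG)-3-hydroxypropanoyl]oxazolidin-2-one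
Product: 15 (1S,2S)-1-(BnG)-2-(ArT)propane-1,3-diol
Conditions: LiBH4, H2O (1 equiv), Et2O/THF, 0 °C
Reagents that add atoms: none
Why: Reductive removal of the auxiliary from the imide gives the primary alcohol (the C3 hydroxymethyl); low temperature limits retro-aldol cleavage, and the triflate and acetal are inert to borohydride.

Step 10
Reactants: 15 (1S,2S)-1-(BnG)-2-(ArT)propane-1,3-diol
Product: 16 (1S,2S)-1-(BnG)-3-(tert-butyldiphenylsilyloxy)-2-(ArT)propan-1-ol
Conditions: t-BuPh2SiCl, imidazole, CH2Cl2, 0 °C
Reagents that add atoms: tert-butyl(chloro)diphenylsilane, CC(C)(C)[Si](Cl)(c1ccccc1)c1ccccc1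
Why: Selective silylation of the primary hydroxyl by a bulky chlorosilane leaves the hindered benzylic alcohol free for the ring closure; this silyl ether is chosen to survive the later acetal hydrolysis and the selective removal of triethylsilyl groups.

Step 11
Reactants: 16 (1S,2S)-1-(BnG)-3-(tert-butyldiphenylsilyloxy)-2-(ArT)propan-1-ol
Product: 17 (2S,3S)-2-(BnG)-3-[(tert-butyldiphenylsilyloxy)methyl]-5-(1,3-dioxolan-2-yl)-7-methoxy-2,3-dihydrobenzofuran
Conditions: Pd(OAc)2 (5 mol%), 2-di-tert-butylphosphino-2',4',6'-triisopropylbiphenyl (7.5 mol%), Cs2CO3, toluene, 80 °C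
Reagents that add atoms: none
Why: Intramolecular Buchwald–Hartwig-type aryl etherification. Pd(OAc)2 is reduced in situ to a zerovalent palladium–phosphine complex that adds oxidatively to the C7a–OTf bond; carbonate-assisted exchange of triflate for the C2 alkoxide gives a six-membered aryl(alkoxo) complex of divalent palladium, and C–O reductive elimination forms O1–C7a and returns zerovalent palladium. The closest known reaction is the palladium-catalysed cyclisation of secondary alcohols bearing an ortho-halo or ortho-sulfonyloxy aryl group to five- to seven-membered oxygen heterocycles with bulky di-tert-butyl biaryl phosphines, which keeps the carbinol configuration. The dihydrofuran ring closes by reductive elimination from the six-membered palladacycle (a 5-exo-type closure onto the arene carbon), so no bond to C2 or C3 is made or broken. No stereocentre is created: C2 and C3 come from anti-aldol adduct 14, C3–H is not acidic under carbonate, and the anti open chain therefore maps onto the cis ring. The selectivity needed is reductive elimination over β-hydride elimination of the secondary alkoxide and over S–O cleavage of the triflate. The bulky electron-rich ligand accelerates C–O reductive elimination, anhydrous Cs2CO3 in toluene keeps the free alkoxide concentration low, and the chelate holds the alkoxide and aryl group together. The acetal, silyl ether and benzyl ether are inert under these conditions.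

Step 12
Reactants: 17 (2S,3S)-2-(BnG)-3-[(tert-butyldiphenylsilyloxy)methyl]-5-(1,3-dioxolan-2-yl)-7-methoxy-2,3-dihydrobenzofuran
Product: 18 (2S,3S)-2-(BnG)-3-[(tert-butyldiphenylsilyloxy)methyl]-7-methoxy-2,3-dihydrobenzofuran-5-carbaldehyde
Conditions: PPTS (cat.), acetone/H2O, 40 °C
Reagents that add atoms: water, O
Why: Acetal hydrolysis; after the ring closure the acetal carbon is para to O1 and hydrolyses under acid too weak to ionise C2–O1 or cleave the silyl ether.

Step 13
Reactants: 9 (S)-4-benzyl-2-oxazolidinone; 19 pent-4-enoyl chloride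
Product: 20 (S)-4-benzyl-3-(pent-4-enoyl)oxazolidin-2-one
Conditions: Et3N, DMAP (cat.), CH2Cl2, 0 °C to rt
Reagents that add atoms: none
Why: DMAP-catalysed N-acylation of the oxazolidinone with an unhindered acid chloride.

Step 14
Reactants: 20 (S)-4-benzyl-3-(pent-4-enoyl)oxazolidin-2-one; 12 4-benzyloxy-3-methoxybenzaldehyde
Product: 22 (S)-4-benzyl-3-{(2R)-2-[(S)-(BnG)(hydroxy)methyl]pent-4-enoyl}oxazolidin-2-one, via trimethylsilyl ether 21 (not isolated)
Conditions: MgCl2 (10 mol%), Et3N, Me3SiCl, EtOAc, rt; then Et3N·3HF, THF, 0 °C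
Reagents that add atoms: none
Why: Evans magnesium-catalysed anti-aldol as in step 8; the chelated Z-enolate reacts on the face opposite the benzyl group and sets C1' and C2' as the anti pair required for an endo ring A.

Step 15
Reactants: 22 (S)-4-benzyl-3-{(2R)-2-[(S)-(BnG)(hydroxy)methyl]pent-4-enoyl}oxazolidin-2-one
Product: 23 (1S,2S)-2-allyl-1-(BnG)propane-1,3-diol
Conditions: LiBH4, H2O (1 equiv), Et2O/THF, 0 °C
Reagents that add atoms: none
Why: Reductive cleavage of the imide turns the first acyl carbon into the C8' hydroxymethyl and returns the auxiliary.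

Step 16
Reactants: 23 (1S,2S)-2-allyl-1-(BnG)propane-1,3-diol
Product: 24 (1S,2S)-2-allyl-1-(BnG)-1,3-bis(triethylsilyloxy)propane
Conditions: Et3SiCl, imidazole, DMF, rt
Reagents that add atoms: chlorotriethylsilane, CC[Si](Cl)(CC)CC
Why: Exhaustive silylation; triethylsilyl ethers survive the oxidations and the aldol yet are removed later with buffered HF while the tert-butyldiphenylsilyl ether stays.

Step 17
Reactants: 24 (1S,2S)-2-allyl-1-(BnG)-1,3-bis(triethylsilyloxy)propane
Product: 25 (3S,4S)-4-(BnG)-4-(triethylsilyloxy)-3-[(triethylsilyloxy)methyl]butanal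
Conditions: OsO4 (cat.), NaIO4, 2,6-lutidine, dioxane/H2O, rt
Reagents that add atoms: osmium tetroxide, O=[Os](=O)(=O)=O; sodium periodate, [Na+].[O-]I(=O)(=O)=O
Why: Lemieux–Johnson cleavage of the terminal alkene unmasks the C4' carbon as an aldehyde; the buffered medium spares the silyl ethers and the electron-rich arene.

Step 18
Reactants: 25 (3S,4S)-4-(BnG)-4-(triethylsilyloxy)-3-[(triethylsilyloxy)methyl]butanal
Product: 26 (3S,4S)-4-(BnG)-4-(triethylsilyloxy)-3-[(triethylsilyloxy)methyl]butanoic acid
Conditions: NaClO2, NaH2PO4, 2-methyl-2-butene, t-BuOH/H2O, 0 °C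
Reagents that add atoms: sodium chlorite, [Na+].[O-]Cl=O
Why: Pinnick oxidation; excess 2-methyl-2-butene intercepts hypochlorite before it can chlorinate the guaiacyl ring.

Step 19
Reactants: 26 (3S,4S)-4-(BnG)-4-(triethylsilyloxy)-3-[(triethylsilyloxy)methyl]butanoic acid; 9 (S)-4-benzyl-2-oxazolidinone
Product: 28 (S)-4-benzyl-3-{(3S,4S)-4-(BnG)-4-(triethylsilyloxy)-3-[(triethylsilyloxy)methyl]butanoyl}oxazolidin-2-one, via mixed pivalic anhydride 27 (not isolated)
Conditions: t-BuCOCl, Et3N, THF, −20 °C; then 9, LiCl, rt
Reagents that add atoms: none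
Why: N-acylation through the mixed anhydride as in step 7; it installs the auxiliary that will control C5' and C6'.

Step 20
Reactants: 18 (2S,3S)-2-(BnG)-3-[(tert-butyldiphenylsilyloxy)methyl]-7-methoxy-2,3-dihydrobenzofuran-5-carbaldehyde; 28 (S)-4-benzyl-3-{(3S,4S)-4-(BnG)-4-(triethylsilyloxy)-3-[(triethylsilyloxy)methyl]butanoyl}oxazolidin-2-one
Product: 29 (S)-4-benzyl-3-{(2R,3S)-2-[(1S,2S)-1-(BnG)-1,3-bis(triethylsilyloxy)propan-2-yl]-3-(DHB)-3-(trimethylsilyloxy)propanoyl}oxazolidin-2-one
Conditions: MgCl2 (50 mol%), Et3N, Me3SiCl, EtOAc, rt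
Reagents that add atoms: chlorotrimethylsilane, C[Si](C)(C)Cl
Why: Third Evans magnesium-catalysed anti-aldol; the auxiliary fixes C5' through the chelated Z-enolate and the boat transition state gives the anti C6' carbinol, which is trapped as its trimethylsilyl ether. The remote dihydrobenzofuran centres play no part, and the basic medium cannot ionise C2–O1.

Step 21
Reactants: 29 (S)-4-benzyl-3-{(2R,3S)-2-[(1S,2S)-1-(BnG)-1,3-bis(triethylsilyloxy)propan-2-yl]-3-(DHB)-3-(trimethylsilyloxy)propanoyl}oxazolidin-2-one
Product: 30 (1S,2S,3S,4S)-1-(BnG)-4-(DHB)-3-(hydroxymethyl)-1-(triethylsilyloxy)-2-[(triethylsilyloxy)methyl]-4-(trimethylsilyloxy)butane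
Conditions: LiBH4, MeOH (1 equiv), THF, 0 °C
Reagents that add atoms: none
Why: Reductive removal of the auxiliary gives the C4' hydroxymethyl; the silylated carbinol cannot undergo retro-aldol cleavage, and any migration of the trimethylsilyl group is harmless because the next step removes it.

Step 22
Reactants: 30 (1S,2S,3S,4S)-1-(BnG)-4-(DHB)-3-(hydroxymethyl)-1-(triethylsilyloxy)-2-[(triethylsilyloxy)methyl]-4-(trimethylsilyloxy)butane
Product: 31 (1S,2S,3S,4S)-1-(BnG)-4-(DHB)-2,3-bis(hydroxymethyl)butane-1,4-diol
Conditions: HF·pyridine, pyridine, THF, 0 °C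
Reagents that add atoms: none
Why: Pyridine-buffered HF removes the trimethylsilyl and both triethylsilyl ethers much faster than the primary tert-butyldiphenylsilyl ether, and is not acidic enough to ionise the p-alkoxybenzylic alcohols.

Step 23
Reactants: 31 (1S,2S,3S,4S)-1-(BnG)-4-(DHB)-2,3-bis(hydroxymethyl)butane-1,4-diol
Product: 33 (1'S,2'S,5'S,6'S)-2'-(BnG)-6'-(DHB)-3,7-dioxabicyclo[3.3.0]octane, via bis-mesylate 32 (not isolated)
Conditions: MeSO2Cl (2.3 equiv), pyridine, 0 °C to rt
Reagents that add atoms: none
Why: The two primary hydroxyls are sulfonylated selectively, and each secondary benzylic hydroxyl then displaces the one mesylate it can reach by 5-exo-tet attack at a primary carbon (double Williamson cyclisation). C2' and C6' keep their configuration, and the anti,anti tetraol gives the bis-endo, cis-fused furofuran under kinetic control.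

Step 24
Reactants: 33 (1'S,2'S,5'S,6'S)-2'-(BnG)-6'-(DHB)-3,7-dioxabicyclo[3.3.0]octane
Product: 34 (1'S,2'S,5'S,6'S)-2'-(BnG)-6'-[(2S,3S)-2-(BnG)-3-(hydroxymethyl)-7-methoxy-2,3-dihydrobenzofuran-5-yl]-3,7-dioxabicyclo[3.3.0]octane
Conditions: Bu4NF, AcOH, THF, rt
Reagents that add atoms: none
Why: Fluoride cleavage of the silyl ether; it is done while both phenols are still benzylated, so no phenoxide can open a benzylic ether through a quinone methide.

Step 25
Reactants: 34 (1'S,2'S,5'S,6'S)-2'-(BnG)-6'-[(2S,3S)-2-(BnG)-3-(hydroxymethyl)-7-methoxy-2,3-dihydrobenzofuran-5-yl]-3,7-dioxabicyclo[3.3.0]octane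
Product: 35 target CNP0303197.1
Conditions: H2 (1 atm), Pd/C (10%), EtOAc/EtOH, rt
Reagents that add atoms: none
Why: Hydrogenolysis of the two aryl benzyl ethers under neutral conditions; aryl benzyl ethers cleave faster than the dialkyl and alkyl aryl benzylic ethers of the two ring systems, so the reaction is stopped at full debenzylation.

## Compound list

1 | vanillin (4-hydroxy-3-methoxybenzaldehyde) | COc1cc(C=O)ccc1O | starting material
2 | allyl bromide | C=CCBr | starting material
3 | 4-allyloxy-3-methoxybenzaldehyde | COc1cc(C=O)ccc1OCC=C | intermediate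
4 | 3-allyl-4-hydroxy-5-methoxybenzaldehyde | COc1cc(C=O)cc(CC=C)c1O | intermediate
5 | 2-allyl-4-formyl-6-methoxyphenyl trifluoromethanesulfonate | COc1cc(C=O)cc(CC=C)c1OS(=O)(=O)C(F)(F)F | intermediate
6 | 2-allyl-4-(1,3-dioxolan-2-yl)-6-methoxyphenyl trifluoromethanesulfonate | O1CCOC1c1cc(OC)c(OS(=O)(=O)C(F)(F)F)c(CC=C)c1 | intermediate
7 | 4-(1,3-dioxolan-2-yl)-2-methoxy-6-(2-oxoethyl)phenyl trifluoromethanesulfonate | O1CCOC1c1cc(OC)c(OS(=O)(=O)C(F)(F)F)c(CC=O)c1 | intermediate
8 | [5-(1,3-dioxolan-2-yl)-3-methoxy-2-(trifluoromethylsulfonyloxy)phenyl]acetic acid | O1CCOC1c1cc(OC)c(OS(=O)(=O)C(F)(F)F)c(CC(=O)O)c1 | intermediate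
9 | (S)-4-benzyl-2-oxazolidinone | O=C1OC[C@H](Cc2ccccc2)N1 | starting material
10 | mixed anhydride of acid 8 with pivalic acid | O1CCOC1c1cc(OC)c(OS(=O)(=O)C(F)(F)F)c(CC(=O)OC(=O)C(C)(C)C)c1 | intermediate
11 | (S)-4-benzyl-3-{[5-(1,3-dioxolan-2-yl)-3-methoxy-2-(trifluoromethylsulfonyloxy)phenyl]acetyl}oxazolidin-2-one | O1CCOC1c1cc(OC)c(OS(=O)(=O)C(F)(F)F)c(CC(=O)N2C(=O)OC[C@@H]2Cc2ccccc2)c1 | intermediate
12 | 4-benzyloxy-3-methoxybenzaldehyde (O-benzylvanillin) | COc1cc(C=O)ccc1OCc1ccccc1 | starting material
13 | trimethylsilyl ether of anti-aldol adduct 14 | O1CCOC1c1cc(OC)c(OS(=O)(=O)C(F)(F)F)c(c1)[C@@H](C(=O)N1C(=O)OC[C@@H]1Cc1ccccc1)[C@@H](c1ccc(OCc2ccccc2)c(OC)c1)O[Si](C)(C)C | intermediate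
14 | (S)-4-benzyl-3-[(2R,3S)-3-(4-benzyloxy-3-methoxyphenyl)-2-[5-(1,3-dioxolan-2-yl)-3-methoxy-2-(trifluoromethylsulfonyloxy)phenyl]-3-hydroxypropanoyl]oxazolidin-2-one (anti) | O1CCOC1c1cc(OC)c(OS(=O)(=O)C(F)(F)F)c(c1)[C@@H](C(=O)N1C(=O)OC[C@@H]1Cc1ccccc1)[C@@H](c1ccc(OCc2ccccc2)c(OC)c1)O | intermediate
15 | (1S,2S)-1-(4-benzyloxy-3-methoxyphenyl)-2-[5-(1,3-dioxolan-2-yl)-3-methoxy-2-(trifluoromethylsulfonyloxy)phenyl]propane-1,3-diol | O1CCOC1c1cc(OC)c(OS(=O)(=O)C(F)(F)F)c(c1)[C@@H](CO)[C@@H](c1ccc(OCc2ccccc2)c(OC)c1)O | intermediate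
16 | (1S,2S)-1-(4-benzyloxy-3-methoxyphenyl)-3-(tert-butyldiphenylsilyloxy)-2-[5-(1,3-dioxolan-2-yl)-3-methoxy-2-(trifluoromethylsulfonyloxy)phenyl]propan-1-ol | O1CCOC1c1cc(OC)c(OS(=O)(=O)C(F)(F)F)c(c1)[C@@H](CO[Si](c1ccccc1)(c1ccccc1)C(C)(C)C)[C@@H](c1ccc(OCc2ccccc2)c(OC)c1)O | intermediate
17 | (2S,3S)-2-(4-benzyloxy-3-methoxyphenyl)-3-[(tert-butyldiphenylsilyloxy)methyl]-5-(1,3-dioxolan-2-yl)-7-methoxy-2,3-dihydrobenzofuran (cis) | O1CCOC1c1cc(OC)c2c(c1)[C@@H](CO[Si](c1ccccc1)(c1ccccc1)C(C)(C)C)[C@@H](c1ccc(OCc3ccccc3)c(OC)c1)O2 | intermediate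
18 | (2S,3S)-2-(4-benzyloxy-3-methoxyphenyl)-3-[(tert-butyldiphenylsilyloxy)methyl]-7-methoxy-2,3-dihydrobenzofuran-5-carbaldehyde | O=Cc1cc(OC)c2c(c1)[C@@H](CO[Si](c1ccccc1)(c1ccccc1)C(C)(C)C)[C@@H](c1ccc(OCc3ccccc3)c(OC)c1)O2 | intermediate
19 | pent-4-enoyl chloride | C=CCCC(=O)Cl | starting material
20 | (S)-4-benzyl-3-(pent-4-enoyl)oxazolidin-2-one | C=CCCC(=O)N1C(=O)OC[C@@H]1Cc1ccccc1 | intermediate
21 | trimethylsilyl ether of anti-aldol adduct 22 | COc1cc([C@@H](O[Si](C)(C)C)[C@@H](CC=C)C(=O)N2C(=O)OC[C@@H]2Cc2ccccc2)ccc1OCc1ccccc1 | intermediate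
22 | (S)-4-benzyl-3-{(2R)-2-[(S)-(4-benzyloxy-3-methoxyphenyl)(hydroxy)methyl]pent-4-enoyl}oxazolidin-2-one (anti) | COc1cc([C@@H](O)[C@@H](CC=C)C(=O)N2C(=O)OC[C@@H]2Cc2ccccc2)ccc1OCc1ccccc1 | intermediate
23 | (1S,2S)-2-allyl-1-(4-benzyloxy-3-methoxyphenyl)propane-1,3-diol | COc1cc([C@@H](O)[C@@H](CC=C)CO)ccc1OCc1ccccc1 | intermediate
24 | (1S,2S)-2-allyl-1-(4-benzyloxy-3-methoxyphenyl)-1,3-bis(triethylsilyloxy)propane | COc1cc([C@@H](O[Si](CC)(CC)CC)[C@@H](CC=C)CO[Si](CC)(CC)CC)ccc1OCc1ccccc1 | intermediate
25 | (3S,4S)-4-(4-benzyloxy-3-methoxyphenyl)-4-(triethylsilyloxy)-3-[(triethylsilyloxy)methyl]butanal | COc1cc([C@@H](O[Si](CC)(CC)CC)[C@@H](CC=O)CO[Si](CC)(CC)CC)ccc1OCc1ccccc1 | intermediate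
26 | (3S,4S)-4-(4-benzyloxy-3-methoxyphenyl)-4-(triethylsilyloxy)-3-[(triethylsilyloxy)methyl]butanoic acid | COc1cc([C@@H](O[Si](CC)(CC)CC)[C@@H](CC(=O)O)CO[Si](CC)(CC)CC)ccc1OCc1ccccc1 | intermediate
27 | mixed anhydride of acid 26 with pivalic acid | COc1cc([C@@H](O[Si](CC)(CC)CC)[C@@H](CC(=O)OC(=O)C(C)(C)C)CO[Si](CC)(CC)CC)ccc1OCc1ccccc1 | intermediate
28 | (S)-4-benzyl-3-{(3S,4S)-4-(4-benzyloxy-3-methoxyphenyl)-4-(triethylsilyloxy)-3-[(triethylsilyloxy)methyl]butanoyl}oxazolidin-2-one | COc1cc([C@@H](O[Si](CC)(CC)CC)[C@@H](CC(=O)N2C(=O)OC[C@@H]2Cc2ccccc2)CO[Si](CC)(CC)CC)ccc1OCc1ccccc1 | intermediate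
29 | anti-aldol adduct of 28 and 18 as its trimethylsilyl ether: the acyl chain is (2R,3S) with C5' as carbon 2 and C6' as carbon 3; C1' and C2' are S | COc1cc([C@@H](O[Si](CC)(CC)CC)[C@H](CO[Si](CC)(CC)CC)[C@@H](C(=O)N2C(=O)OC[C@@H]2Cc2ccccc2)[C@H](O[Si](C)(C)C)c2cc(OC)c3c(c2)[C@@H](CO[Si](c2ccccc2)(c2ccccc2)C(C)(C)C)[C@@H](c2ccc(OCc4ccccc4)c(OC)c2)O3)ccc1OCc1ccccc1 | intermediate
30 | (1S,2S,3S,4S)-1-(ring A aryl)-4-(ring B aryl)-3-(hydroxymethyl)-1-(triethylsilyloxy)-2-[(triethylsilyloxy)methyl]-4-(trimethylsilyloxy)butane | COc1cc([C@@H](O[Si](CC)(CC)CC)[C@H](CO[Si](CC)(CC)CC)[C@@H](CO)[C@H](O[Si](C)(C)C)c2cc(OC)c3c(c2)[C@@H](CO[Si](c2ccccc2)(c2ccccc2)C(C)(C)C)[C@@H](c2ccc(OCc4ccccc4)c(OC)c2)O3)ccc1OCc1ccccc1 | intermediate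
31 | (1S,2S,3S,4S)-1-(4-benzyloxy-3-methoxyphenyl)-4-(ring B aryl)-2,3-bis(hydroxymethyl)butane-1,4-diol, tert-butyldiphenylsilyl ether retained | COc1cc([C@@H](O)[C@H](CO)[C@@H](CO)[C@H](O)c2cc(OC)c3c(c2)[C@@H](CO[Si](c2ccccc2)(c2ccccc2)C(C)(C)C)[C@@H](c2ccc(OCc4ccccc4)c(OC)c2)O3)ccc1OCc1ccccc1 | intermediate
32 | bis(methanesulfonate) of the two primary hydroxyls of 31 | COc1cc([C@@H](O)[C@H](COS(C)(=O)=O)[C@@H](COS(C)(=O)=O)[C@H](O)c2cc(OC)c3c(c2)[C@@H](CO[Si](c2ccccc2)(c2ccccc2)C(C)(C)C)[C@@H](c2ccc(OCc4ccccc4)c(OC)c2)O3)ccc1OCc1ccccc1 | intermediate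
33 | (1'S,2'S,5'S,6'S)-2'-(4-benzyloxy-3-methoxyphenyl)-6'-{(2S,3S)-2-(4-benzyloxy-3-methoxyphenyl)-3-[(tert-butyldiphenylsilyloxy)methyl]-7-methoxy-2,3-dihydrobenzofuran-5-yl}-3,7-dioxabicyclo[3.3.0]octane (bis-endo) | COc1cc([C@H]2OC[C@@H]3[C@H]2CO[C@@H]3c2cc(OC)c3c(c2)[C@@H](CO[Si](c2ccccc2)(c2ccccc2)C(C)(C)C)[C@@H](c2ccc(OCc4ccccc4)c(OC)c2)O3)ccc1OCc1ccccc1 | intermediate
34 | dibenzyl ether of the target (free C3 hydroxymethyl) | COc1cc([C@H]2OC[C@@H]3[C@H]2CO[C@@H]3c2cc(OC)c3c(c2)[C@@H](CO)[C@@H](c2ccc(OCc4ccccc4)c(OC)c2)O3)ccc1OCc1ccccc1 | intermediate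
35 | CNP0303197.1: (1'S,2'S,5'S,6'S)-2'-(4-hydroxy-3-methoxyphenyl)-6'-[(2S,3S)-2-(4-hydroxy-3-methoxyphenyl)-3-(hydroxymethyl)-7-methoxy-2,3-dihydrobenzofuran-5-yl]-3,7-dioxabicyclo[3.3.0]octane | COc1cc([C@H]2OC[C@@H]3[C@H]2CO[C@@H]3c2cc(OC)c3c(c2)[C@@H](CO)[C@@H](c2ccc(O)c(OC)c2)O3)ccc1O | target

## Step count and risks

Total: 25 steps. Longest linear sequence: 18 steps (steps 1–12 and 20–25, from vanillin). The ring A branch (steps 13–19) is 7 steps before the union.

**Step 11 (key step).** The most likely failure is loss of the triflate by S–O cleavage (triflyl transfer to the C2 alkoxide or to carbonate) before a slow oxidative addition at the doubly ortho-substituted C7a. Behind that comes β-hydride elimination from the palladium alkoxide, which would give the ketone and the reduced arene.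
Fallback: from 16, Miyaura borylation (PdCl2(dppf), bis(pinacolato)diboron, KOAc, dioxane; dppf = 1,1'-bis(diphenylphosphino)ferrocene) would give the aryl pinacol boronate F1. A copper-mediated oxidative O-arylation of the free C2 hydroxyl (Chan–Lam coupling; Cu(OAc)2, pyridine, O2, 4 Å sieves, CH2Cl2) then closes the same O1–C7a bond, again without touching C2, and returns to 17. No strongly basic alkoxide is generated on this path.

**Step 8.** The ortho-triflyloxy arylacetyl enolate is hindered and well stabilised. Retro-aldol equilibration before the aldolate is silylated could erode the anti selectivity, and the facial sense rests on the stated assumption.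
Fallback: from acid 8, coupling with (R)-4-benzylthiazolidine-2-thione (carbodiimide, DMAP) would give the N-acylthiazolidinethione F2. Its MgBr2·OEt2-catalysed anti-aldol addition to 12 (Et3N, Me3SiCl, EtOAc) would give the silyl ether F3; the antipodal auxiliary is chosen because this enolate system is reported to give the other anti sense for a given auxiliary configuration. Et3N·3HF frees the alcohol F4, and NaBH4 in THF/EtOH removes this more labile auxiliary to return to diol 15.

**Step 20.** Low conversion is the main concern: the imide 28 is β-branched and the aldehyde 18 is a deactivated p-alkoxybenzaldehyde, so enolate addition may be slow and the existing C1' centre may oppose the auxiliary.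
Fallback: from acid 26, PPTS in methanol removes the primary triethylsilyl group to give the hydroxy acid F5, which lactonises to the β-substituted butyrolactone F6. Its lithium enolate (LiN(SiMe3)2, THF, −78 °C) adds to 18 trans to the ring substituent, and the fixed E-enolate geometry favours the anti carbinol through a Zimmerman–Traxler chair, giving the hydroxy lactone F7. LiBH4 reduction to the triol F8 and HF·pyridine desilylation return to tetraol 31. Here the sense at C5' comes from the substrate, not from an auxiliary.

**Step 23.** Sulfonylation of a secondary benzylic hydroxyl would be followed by ionisation and closure to exo isomers. Alternatively, a primary hydroxyl may attack the first mesylate before the second is formed, which would give a 3,4-disubstituted tetrahydrofuran.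
Fallback: from 31, a double Mitsunobu cyclodehydration (PPh3, diisopropyl azodicarboxylate, THF, 0 °C) activates the less hindered primary hydroxyls as alkoxyphosphonium ions without forming a sulfonate at the benzylic positions, and returns to 33. This fallback makes no new compound (F0).

**Step 25.** Once the phenols are free, the benzylic C–O bonds (C2–O1, C2'–O3', C6'–O7') become prone to over-reduction on the palladium surface.
Fallback: from 33, palladium-catalysed silane transfer (Pd(OAc)2, Et3SiH, Et3N, CH2Cl2) would cleave the benzyl ethers and deliver the phenols directly as the bis(triethylsilyl) aryl ether F9, so no free p-hydroxybenzyl ether meets the catalyst. One buffered fluoride treatment (Bu4NF, AcOH, THF) then removes all three silyl groups and arrives at 35.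

## Further compounds

F1 | step 11 | (1S,2S)-1-(4-benzyloxy-3-methoxyphenyl)-3-(tert-butyldiphenylsilyloxy)-2-[5-(1,3-dioxolan-2-yl)-3-methoxy-2-(4,4,5,5-tetramethyl-1,3,2-dioxaborolan-2-yl)phenyl]propan-1-ol | O1CCOC1c1cc(OC)c(B2OC(C)(C)C(C)(C)O2)c(c1)[C@@H](CO[Si](c1ccccc1)(c1ccccc1)C(C)(C)C)[C@@H](c1ccc(OCc2ccccc2)c(OC)c1)O
F2 | step 8 | (R)-4-benzyl-3-{[5-(1,3-dioxolan-2-yl)-3-methoxy-2-(trifluoromethylsulfonyloxy)phenyl]acetyl}thiazolidine-2-thione | O1CCOC1c1cc(OC)c(OS(=O)(=O)C(F)(F)F)c(CC(=O)N2C(=S)SC[C@H]2Cc2ccccc2)c1
F3 | step 8 | trimethylsilyl ether of the (2R,3S) anti-aldol adduct on the (R)-thiazolidinethione | O1CCOC1c1cc(OC)c(OS(=O)(=O)C(F)(F)F)c(c1)[C@@H](C(=O)N1C(=S)SC[C@H]1Cc1ccccc1)[C@@H](c1ccc(OCc2ccccc2)c(OC)c1)O[Si](C)(C)C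
F4 | step 8 | (2R,3S) anti-aldol adduct on the (R)-thiazolidinethione, free alcohol | O1CCOC1c1cc(OC)c(OS(=O)(=O)C(F)(F)F)c(c1)[C@@H](C(=O)N1C(=S)SC[C@H]1Cc1ccccc1)[C@@H](c1ccc(OCc2ccccc2)c(OC)c1)O
F5 | step 20 | (3S,4S)-4-(4-benzyloxy-3-methoxyphenyl)-3-(hydroxymethyl)-4-(triethylsilyloxy)butanoic acid | COc1cc([C@@H](O[Si](CC)(CC)CC)[C@@H](CC(=O)O)CO)ccc1OCc1ccccc1
F6 | step 20 | (S)-4-[(S)-(4-benzyloxy-3-methoxyphenyl)(triethylsilyloxy)methyl]dihydrofuran-2(3H)-one | COc1cc([C@@H](O[Si](CC)(CC)CC)[C@H]2CC(=O)OC2)ccc1OCc1ccccc1
F7 | step 20 | trans-3,4-disubstituted lactone: aldol adduct of F6 with 18, anti carbinol at C6' | COc1cc([C@@H](O[Si](CC)(CC)CC)[C@@H]2COC(=O)[C@H]2[C@H](O)c2cc(OC)c3c(c2)[C@@H](CO[Si](c2ccccc2)(c2ccccc2)C(C)(C)C)[C@@H](c2ccc(OCc4ccccc4)c(OC)c2)O3)ccc1OCc1ccccc1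
F8 | step 20 | triol from reduction of F7, C2' oxygen still triethylsilylated | COc1cc([C@@H](O[Si](CC)(CC)CC)[C@H](CO)[C@@H](CO)[C@H](O)c2cc(OC)c3c(c2)[C@@H](CO[Si](c2ccccc2)(c2ccccc2)C(C)(C)C)[C@@H](c2ccc(OCc4ccccc4)c(OC)c2)O3)ccc1OCc1ccccc1
F0 | step 23 | none | none
F9 | step 25 | bis(triethylsilyl) aryl ether of the furofuran, tert-butyldiphenylsilyl ether retained | COc1cc([C@H]2OC[C@@H]3[C@H]2CO[C@@H]3c2cc(OC)c3c(c2)[C@@H](CO[Si](c2ccccc2)(c2ccccc2)C(C)(C)C)[C@@H](c2ccc(O[Si](CC)(CC)CC)c(OC)c2)O3)ccc1O[Si](CC)(CC)CC
A1 | alternative 1 | exo-6-(4-benzyloxy-3-methoxyphenyl)-3-oxabicyclo[3.1.0]hexan-2-one | COc1cc([C@@H]2[C@@H]3[C@H]2COC3=O)ccc1OCc1ccccc1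
A2 | alternative 1 | 6-endo-(4-benzyloxy-3-methoxyphenyl)-3,7-dioxabicyclo[3.3.0]octan-2-one | COc1cc([C@H]2OC[C@@H]3[C@H]2COC3=O)ccc1OCc1ccccc1
A3 | alternative 2 | 2-(4-benzyloxy-3-methoxyphenyl)-6-bromo-3-diazo-8-methoxychroman-4-one | Brc1cc(OC)c2c(c1)C(=O)C(=[N+]=[N-])[C@@H](c1ccc(OCc3ccccc3)c(OC)c1)O2
A4 | alternative 2 | methyl cis-2-(4-benzyloxy-3-methoxyphenyl)-5-bromo-7-methoxy-2,3-dihydrobenzofuran-3-carboxylate | Brc1cc(OC)c2c(c1)[C@@H](C(=O)OC)[C@@H](c1ccc(OCc3ccccc3)c(OC)c1)O2
A5 | alternative 3 | cis-2-(4-benzyloxy-3-methoxyphenyl)-3-(hydroxymethyl)-2,3-dihydrofuran | COc1cc([C@H]2OC=C[C@H]2CO)ccc1OCc1ccccc1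
A6 | alternative 3 | dimethyl acetal of cis-3-(acetoxymethyl)-2-(4-benzyloxy-3-methoxyphenyl)-7-methoxy-2,3-dihydrobenzofuran-5-carbaldehyde | COC(OC)c1cc(OC)c2c(c1)[C@@H](COC(C)=O)[C@@H](c1ccc(OCc3ccccc3)c(OC)c1)O2
A7 | alternative 3 | bis-endo 4-methoxy furofuran acetal | COc1cc([C@H]2O[C@H](OC)[C@@H]3[C@H]2CO[C@@H]3c2cc(OC)c3c(c2)[C@@H](COC(C)=O)[C@@H](c2ccc(OCc4ccccc4)c(OC)c2)O3)ccc1OCc1ccccc1
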